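The earlier runs and the new flask were computed with made-up constants, noise included.

The reading comes at 2.0 h, and the flasks asked about share one charge and differ in temperature.

the same everywhere: substrate 0.50 M; free catalyst 0.43 mM
- Friday's: added ligand 0.11 mM; temperature 65 °C; run made earlier
- Tuesday's: added ligand 0.17 mM; temperature 105 °C; run made earlier
- green: added ligand 0.22 mM; temperature 110 °C; time 2.0 h
- grey: added ligand 0.22 mM; temperature 80 °C; time 2.0 h
- ochre: added ligand 0.22 mM; temperature 130 °C; time 2.0 h
- violet: added ligand 0.22 mM; temperature 70 °C; time 2.0 h
- amber: added ligand 0.22 mM; temperature 140 °C; time 2.0 h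

| run | time / h | target / % |
|---|---|---|
| Friday's | 1.50 | 3.5 |
| Friday's | 5.00 | 5.7 |
| Friday's | 8.00 | 5.5 |
| Friday's | 12.0 | 6.1 |
| Friday's | 20.0 | 6.0 |
| Friday's | 25.0 | 6.6 |
| Tuesday's | 0.167 | 15.2 |
| Tuesday's | 0.500 | 22.9 |
| Tuesday's | 0.833 | 21.4 |
| Tuesday's | 1.33 | 20.2 |
| Tuesday's | 2.00 | 18.9 |
| Tuesday's | 2.50 | 18.2 |

(readings scatter by 0.5 percentage points)

* the flasks by amount of target, in percent of the substrate charged, highest first, at 2.0 h (green / grey / ochre / violet / amber)
* the amount of target, in percent of the substrate charged of the flask you put first, at 2.0 h
* the amount of target, in percent of the substrate charged of the flask you put last, at 2.0 h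

My colleague reads added ligand as the maker of active catalyst, so target should go with it: Tuesday's last reading, scaled from 0.17 mM to 0.22 mM of ligand, gives 23.6 % for green, and hotter flasks should lose target, as Tuesday's run does after its 22.9 %.

I read the ligand the other way. It pairs with free catalyst and takes it out of use; as a first reckoning the pairing is fast and complete, with ligand the limiting reagent. That leaves [free catalyst] at 0.320 mM in Friday's run, 0.260 mM in Tuesday's and 0.210 mM in the new flasks. Both runs change ligand and temperature together, so they prove neither of us right.

Let substrate leave by two routes, one uncatalysed to target and one catalysed past it. The mean of Friday's readings from 8.00 h on, 6.05 %, then gives S = 0.0206 mM, and Tuesday's reading of 18.9 % at the asked time, lower than that run's 22.9 %, gives S = 0.0606 mM; both values carry the scatter of the readings. Here S is the even-split concentration, the [free catalyst] at which the two routes share substrate equally, so target's share is S/(S + [free catalyst]).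

If S grows by a constant factor per degree, amber has S = 0.156 mM and a share of 42.6 %, a long extrapolation. Violet has S = 0.0236 mM and a share of 10.1 %. Cut roughly to the fraction of that mean which Friday's run showed at its first reading, in a colder flask and at an earlier time, violet comes to 5.84 %. My order is amber, ochre, green, grey, violet.

The forecast took my colleague's side, with green > grey > violet > ochre > amber, 23 % first and 1.5 % last, its top being the scaled reading, on the ground that “active catalyst scales with added ligand”.

The flasks give amber > ochre > green > grey > violet, from 28.6 % in amber to 5.88 % in violet, and my amber stood 14 percentage points too high. Amber at 2.00 h holds 70.6 % of its added ligand unpaired, grey 9.67 %. Put back into the rule, amber's extrapolated S and amber's result ask for 0.388 mM of free catalyst, not my 0.210 mM. Scaling with ligand is a view for temperatures beside Tuesday's: in green it stands 3.8 points above the flask.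

    substrate ⇌ target (K = 5.40, k = 0.0360 /min, Ea = 107 kJ/mol, ΔH = 6.00 kJ/mol)
    target ⇌ isomer of the product A (K = 1.60, k = 0.0170 /min, Ea = 116 kJ/mol, ΔH = −40.0 kJ/mol)
    isomer of the product A + free catalyst ⇌ isomer of the product B + free catalyst, rate k3*[free catalyst]*[isomer of the product A] forward; the back reaction follows from the equilibrium constant (K = 1.50, k = 69.0 /M/min, Ea = 59.0 kJ/mol, ΔH = 23.0 kJ/mol)
    isomer of the product B + free catalyst ⇌ substrate + free catalyst, rate k4*[free catalyst]*[isomer of the product B] forward; the back reaction follows from the equilibrium constant (k = 16.0 /M/min, Ea = 69.0 kJ/mol)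
    free catalyst + added ligand ⇌ idle complex, settled at all times (K = 16000 /M, ΔH = −35.0 kJ/mol)
    substrate ⇌ dormant form (K = 0.420, k = 0.0100 /min, Ea = 127 kJ/mol, ΔH = −2.00 kJ/mol)
    free catalyst + target → spent catalyst (k = 0.0170 /M/min, Ea = 89.0 kJ/mol)
    (constants at 110 °C)

A flask like violet kept at 85 °C lies half way between the temperatures of the two runs, so S is 0.0353 mM and target's share 14.4 %. That flask holds 15.4 % of target at 2.00 h, with 14.5 % of substrate still there.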